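**Strategy.** The carbocycle of tetrahydrochromone ring A (C4a, C5, C6, C7, C8, C8a) is disconnected at C4a–C5 and C6–C7. Because C4a carries the C4 carbonyl of the γ-pyrone, a CO2 bridge from C4a to C7 makes the C4a=C8a–C8=C7 unit a chelating, electron-poor 2-pyrone diene (a pyrano[4,3-b]pyran-4,5-dione). One inverse-electron-demand Diels–Alder reaction with an (E)-2-aryloxyvinyl acetate that already carries the second chromone forms both bonds. After loss of CO2 it fixes the trans C5–OAr/C6–O pair and leaves a C7=C8 alkene. Hydroxyl-directed epoxidation and opening at C7 by the neighbouring phenol then close the dioxepine and set C7 and C8.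

Key step: step 8

Remark: 4-hydroxy-2H-pyran-2-one (1) is taken as a catalogue compound.
Remark: the sense of induction of the (S,S)-ligand in step 8 is assigned by analogy with other chelating 1,3-dicarbonyl substrates and would be confirmed on the first run; the (R,R)-ligand gives the antipode.

Step 1
Reactants: 1 4-hydroxy-2H-pyran-2-one
Product: 2 3-acetyl-4-hydroxy-2H-pyran-2-one
Conditions: AcOH, DCC, DMAP, CH2Cl2, 0 °C to rt
Reagents that add atoms: acetic acid, CC(=O)O
Why: O-acylation of the vinylogous acid followed by DMAP-mediated O-to-C acyl migration (Fries-type rearrangement) should place the acetyl group at C3, the only nucleophilic ring carbon.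

Step 2
Reactants: 2 3-acetyl-4-hydroxy-2H-pyran-2-one; 3 methyl 3-(4-methoxyphenyl)propanoate
Product: 5 2-[2-(4-methoxyphenyl)ethyl]-4H,5H-pyrano[4,3-b]pyran-4,5-dione, via triketone 4 (not isolated)
Conditions: LiN(SiMe3)2 (3.2 equiv), THF, −78 to 0 °C; then conc. HCl, AcOH, 60 °C
Reagents that add atoms: none
Why: Claisen condensation of the dianion (4-oxide plus acetyl enolate) with the ester gives the 1,3-diketone side chain, and acid then closes the γ-pyrone by attack of the 4-hydroxyl on the distal ketone and loss of water, as in chromone syntheses from 2-hydroxyaryl 1,3-diketones.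

Step 3
Reactants: 6 1-(2-hydroxy-4,5-dimethoxyphenyl)ethanone; 7 ethyl 3-phenylpropanoate
Product: 9 6,7-dimethoxy-2-(2-phenylethyl)-4H-chromen-4-one, via diketone 8 (not isolated)
Conditions: LiN(SiMe3)2 (3.2 equiv), THF, −78 °C to rt; then conc. HCl, AcOH, 80 °C
Reagents that add atoms: none
Why: Claisen condensation of the acetophenone dianion with the ester followed by acid-catalysed cyclodehydration is the standard entry to 2-(2-phenylethyl)chromones.

Step 4
Reactants: 9 6,7-dimethoxy-2-(2-phenylethyl)-4H-chromen-4-one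
Product: 10 6,7-dihydroxy-2-(2-phenylethyl)-4H-chromen-4-one
Conditions: BBr3 (4 equiv), CH2Cl2, −78 °C to rt; then MeOH, H2O
Reagents that add atoms: none
Why: Lewis-acid-mediated cleavage of both aryl methyl ethers (bromide attack on the O-methyl of the boron-complexed ether) should free the catechol without touching the chromone.

Step 5
Reactants: 10 6,7-dihydroxy-2-(2-phenylethyl)-4H-chromen-4-one; 11 2-bromo-1,1-diethoxyethane
Product: 13 7-(2,2-diethoxyethoxy)-4-oxo-2-(2-phenylethyl)-4H-chromen-6-yl acetate, via monoalkylated phenol 12 (not isolated)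
Conditions: K2CO3 (1.1 equiv), NaI (cat.), DMF, 90 °C, N2; then Ac2O, pyridine, rt
Reagents that add atoms: acetic anhydride, CC(=O)OC(C)=O
Why: One equivalent of carbonate should deprotonate only the more acidic 7-hydroxyl (para to the chromone carbonyl), so the Williamson alkylation is expected at O7; the remaining 6-hydroxyl is then acetylated in the same flask.

Step 6
Reactants: 13 7-(2,2-diethoxyethoxy)-4-oxo-2-(2-phenylethyl)-4H-chromen-6-yl acetate
Product: 14 4-oxo-7-(2-oxoethoxy)-2-(2-phenylethyl)-4H-chromen-6-yl acetate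
Conditions: TFA, H2O, CH2Cl2, 0 °C to rt
Reagents that add atoms: water, O
Why: Acid hydrolysis of the diethyl acetal should give the aryloxyacetaldehyde while the aryl acetate survives; the acetate also prevents lactol formation with the neighbouring oxygen.

Step 7
Reactants: 14 4-oxo-7-(2-oxoethoxy)-2-(2-phenylethyl)-4H-chromen-6-yl acetate
Product: 15 7-{[(E)-2-acetoxyethenyl]oxy}-4-oxo-2-(2-phenylethyl)-4H-chromen-6-yl acetate
Conditions: Ac2O, Et3N, DMAP (cat.), THF, 50 °C; E isomer isolated by chromatography, Z isomer re-equilibrated (PhSSPh cat., hν) and recycled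
Reagents that add atoms: acetic anhydride, CC(=O)OC(C)=O
Why: O-acylation of the aldehyde enolate gives the enol acetate; both geometric isomers are expected, and only the E isomer (expected to show the larger vicinal coupling) is carried on because its geometry becomes the trans C5/C6 relationship.

Step 8
Reactants: 5 2-[2-(4-methoxyphenyl)ethyl]-4H,5H-pyrano[4,3-b]pyran-4,5-dione; 15 7-{[(E)-2-acetoxyethenyl]oxy}-4-oxo-2-(2-phenylethyl)-4H-chromen-6-yl acetate
Product: 17 (5R,6R)-5-{[6-acetoxy-4-oxo-2-(2-phenylethyl)-4H-chromen-7-yl]oxy}-2-[2-(4-methoxyphenyl)ethyl]-4-oxo-5,6-dihydro-4H-chromen-6-yl acetate, via bridged lactone cycloadduct 16 (not isolated)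
Conditions: 5 (1.5 equiv), Cu(OTf)2 (10 mol %), (S,S)-t-Bu-box (11 mol %), 4 Å MS, CH2Cl2, 0 °C to rt; filtration through Florisil; then toluene, NaHCO3, 80 °C
Reagents that add atoms: none
Why: The divalent copper–bis(oxazoline) complex chelates the C4 ketone and the lactone carbonyl, both on C4a, and lowers the LUMO of the C4a=C8a–C8=C7 diene, so that the acetoxy-bearing alkene carbon (β to the aryloxy donor) attacks C7, the δ-carbon of both carbonyls, and the aryloxy-stabilised carbon closes onto C4a in an asynchronous inverse-electron-demand [4+2] cycloaddition; heating the bridged lactone 16 then expels CO2 by retro-[4+2] cycloaddition and leaves the C4a=C8a/C7=C8 diene of 17. The closest known reaction type is the Lewis-acid-catalysed inverse-electron-demand Diels–Alder reaction of 3-acyl- and 3-alkoxycarbonyl-2-pyrones with enol ethers followed by thermal decarboxylation to cyclohexa-1,3-dienes, 2-alkoxyvinyl acetates being established dienophiles of this polarity. The only ring retained, the carbocycle C4a–C5–C6–C7–C8–C8a, is closed by intermolecular [4+2] cycloaddition in which the C4a–C5 and C6–C7 bonds form suprafacially on the alkene. C5 and C6 become trans because the alkene is E, and their absolute configuration should follow from the alkene face that is presented, which is fixed by the tert-butyl group of the ligand shielding one face of the chelated diene together with the endo preference of the aryloxy group; the C4a and C7 centres of 16 vanish on CO2 loss. The step needs regioselectivity, secured by the matched polarisation just described, and enantioselectivity, which requires both diene-face and endo control because an exo adduct on the same diene face would lead to the enantiomer. It also needs 17 to survive without aromatising, which is helped by both possible 1,2-eliminations being syn in the trans isomer and by removing the Lewis acid and buffering with NaHCO3 before heating.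

Step 9
Reactants: 17 (5R,6R)-5-{[6-acetoxy-4-oxo-2-(2-phenylethyl)-4H-chromen-7-yl]oxy}-2-[2-(4-methoxyphenyl)ethyl]-4-oxo-5,6-dihydro-4H-chromen-6-yl acetate
Product: 18 (5R,6R)-6-hydroxy-5-{[6-hydroxy-4-oxo-2-(2-phenylethyl)-4H-chromen-7-yl]oxy}-2-[2-(4-methoxyphenyl)ethyl]-5,6-dihydro-4H-chromen-4-one
Conditions: K2CO3 (0.3 equiv), MeOH, 0 °C, short reaction time; AcOH quench
Reagents that add atoms: none
Why: Mild transesterification should remove the aryl and the allylic acetate without touching C5 or C6; low temperature is chosen to suppress conjugate addition of the phenoxide to C7 and base-induced aromatisation.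

Step 10
Reactants: 18 (5R,6R)-6-hydroxy-5-{[6-hydroxy-4-oxo-2-(2-phenylethyl)-4H-chromen-7-yl]oxy}-2-[2-(4-methoxyphenyl)ethyl]-5,6-dihydro-4H-chromen-4-one
Product: 20 (+)-4'-methoxyaquisinenone G, via epoxy alcohol 19 (not isolated)
Conditions: VO(acac)2 (5 mol %), t-BuOOH (1.1 equiv), CH2Cl2, 0 °C to rt; then K2CO3, MeOH, rt
Reagents that add atoms: tert-butyl hydroperoxide, CC(C)(C)OO
Why: Vanadium-catalysed epoxidation of the cyclic allylic alcohol should deliver oxygen to C7=C8 on the face of the 6-hydroxyl (syn), and the phenoxide held on the opposite face through the C5 ether then opens the epoxide at C7 with inversion (7-exo, trans-diaxial opening), setting C7 and C8 and closing the dioxepine.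

**Compound list**

1 | 4-hydroxy-2H-pyran-2-one | O=c1cc(O)cco1 | starting material
2 | 3-acetyl-4-hydroxy-2H-pyran-2-one | CC(=O)c1c(O)ccoc1=O | intermediate
3 | methyl 3-(4-methoxyphenyl)propanoate | COC(=O)CCc1ccc(OC)cc1 | starting material
4 | 4-hydroxy-3-[5-(4-methoxyphenyl)-3-oxopentanoyl]-2H-pyran-2-one (triketone) | COc1ccc(CCC(=O)CC(=O)c2c(O)ccoc2=O)cc1 | intermediate
5 | 2-[2-(4-methoxyphenyl)ethyl]-4H,5H-pyrano[4,3-b]pyran-4,5-dione | COc1ccc(CCc2cc(=O)c3c(o2)ccoc3=O)cc1 | intermediate
6 | 1-(2-hydroxy-4,5-dimethoxyphenyl)ethanone | CC(=O)c1cc(OC)c(OC)cc1O | starting material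
7 | ethyl 3-phenylpropanoate | CCOC(=O)CCc1ccccc1 | starting material
8 | 1-(2-hydroxy-4,5-dimethoxyphenyl)-5-phenylpentane-1,3-dione (diketone) | COc1cc(O)c(C(=O)CC(=O)CCc2ccccc2)cc1OC | intermediate
9 | 6,7-dimethoxy-2-(2-phenylethyl)-4H-chromen-4-one | COc1cc2oc(CCc3ccccc3)cc(=O)c2cc1OC | intermediate
10 | 6,7-dihydroxy-2-(2-phenylethyl)-4H-chromen-4-one | Oc1cc2oc(CCc3ccccc3)cc(=O)c2cc1O | intermediate
11 | 2-bromo-1,1-diethoxyethane | CCOC(CBr)OCC | starting material
12 | 7-(2,2-diethoxyethoxy)-6-hydroxy-2-(2-phenylethyl)-4H-chromen-4-one | CCOC(COc1cc2oc(CCc3ccccc3)cc(=O)c2cc1O)OCC | intermediate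
13 | 7-(2,2-diethoxyethoxy)-4-oxo-2-(2-phenylethyl)-4H-chromen-6-yl acetate | CCOC(COc1cc2oc(CCc3ccccc3)cc(=O)c2cc1OC(C)=O)OCC | intermediate
14 | 4-oxo-7-(2-oxoethoxy)-2-(2-phenylethyl)-4H-chromen-6-yl acetate | O=CCOc1cc2oc(CCc3ccccc3)cc(=O)c2cc1OC(C)=O | intermediate
15 | 7-{[(E)-2-acetoxyethenyl]oxy}-4-oxo-2-(2-phenylethyl)-4H-chromen-6-yl acetate | CC(=O)O/C=C/Oc1cc2oc(CCc3ccccc3)cc(=O)c2cc1OC(C)=O | intermediate
16 | bridged lactone cycloadduct: CO2 bridge between C4a and C7 intact, C8=C8a double bond, 5-aryloxy syn to C8=C8a (endo), 6-acetoxy syn to the lactone bridge (exo) | COc1ccc(CCC2=CC(=O)[C@]34C(=O)O[C@H](C=C3O2)[C@@H](OC(C)=O)[C@@H]4Oc5cc6oc(CCc7ccccc7)cc(=O)c6cc5OC(C)=O)cc1 | intermediate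
17 | (5R,6R)-5-{[6-acetoxy-4-oxo-2-(2-phenylethyl)-4H-chromen-7-yl]oxy}-2-[2-(4-methoxyphenyl)ethyl]-4-oxo-5,6-dihydro-4H-chromen-6-yl acetate | COc1ccc(CCc2cc(=O)c3c(o2)C=C[C@@H](OC(C)=O)[C@@H]3Oc4cc5oc(CCc6ccccc6)cc(=O)c5cc4OC(C)=O)cc1 | intermediate
18 | (5R,6R)-6-hydroxy-5-{[6-hydroxy-4-oxo-2-(2-phenylethyl)-4H-chromen-7-yl]oxy}-2-[2-(4-methoxyphenyl)ethyl]-5,6-dihydro-4H-chromen-4-one | COc1ccc(CCc2cc(=O)c3c(o2)C=C[C@@H](O)[C@@H]3Oc4cc5oc(CCc6ccccc6)cc(=O)c5cc4O)cc1 | intermediate
19 | (5R,6S,7S,8S)-7,8-epoxy-6-hydroxy-5-{[6-hydroxy-4-oxo-2-(2-phenylethyl)-4H-chromen-7-yl]oxy}-2-[2-(4-methoxyphenyl)ethyl]-5,6,7,8-tetrahydro-4H-chromen-4-one | COc1ccc(CCc2cc(=O)c3c(o2)[C@H]4O[C@H]4[C@@H](O)[C@@H]3Oc5cc6oc(CCc7ccccc7)cc(=O)c6cc5O)cc1 | intermediate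
20 | (+)-4'-methoxyaquisinenone G, (5R,6S,7R,8S): C5–O–C7' and C7–O–C6' ether bridges to the 2-(2-phenylethyl)chromone, 6,8-diol | COc1ccc(CCc2cc(=O)c3c(o2)[C@@H](O)[C@@H]2Oc4cc5c(=O)cc(CCc6ccccc6)oc5cc4O[C@H]3[C@@H]2O)cc1 | target

**Totals.** 10 steps in all; longest linear sequence 8 steps (steps 3 to 10, from 6 and 7 to 20).

**Steps most likely to fail**

1. Step 8. The cycloaddition may discriminate poorly between the two diene faces or between endo and exo approach, which would erode enantiomeric purity. The dienophile may also be too weak a nucleophile, or the diene may aromatise during CO2 loss.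

2. Step 7. Enolate O-acylation may favour the Z isomer (cis effect of two vicinal oxygens), leaving little E-15, and equilibration may be slow. Fallback (geometry set by anti-elimination instead of enolate acylation): from 14, addition of acetyl chloride (ZnCl2 cat., CH2Cl2, 0 °C) gives the 1-chloroalkyl acetate F1. Dehydrochlorination with DBU (THF, 0 °C to rt) should pass through the anti-periplanar arrangement that keeps the two oxygen substituents apart and so favour the E alkene, returning to the route at 15.

3. Step 10. The free phenol may be oxidised by the vanadium peroxide, or the epoxide may open early or unselectively while oxidant is still present. Fallback (oxidation decoupled from ring closure by masking the phenol): from 18, chemoselective silylation of the phenol (t-BuMe2SiCl, imidazole, DMF, 0 °C) gives the silyl ether F2. Directed epoxidation (VO(acac)2, t-BuOOH, CH2Cl2) gives the isolable epoxy alcohol F3. Fluoride (Bu4NF, THF, 0 °C) then releases the phenoxide, which closes onto C7 and returns to the route at 20.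

**Further compounds**

F1 | step 7 | 7-(2-acetoxy-2-chloroethoxy)-4-oxo-2-(2-phenylethyl)-4H-chromen-6-yl acetate (racemic at the chlorine-bearing carbon) | CC(=O)OC(Cl)COc1cc2oc(CCc3ccccc3)cc(=O)c2cc1OC(C)=O
F2 | step 10 | (5R,6R)-5-{[6-(tert-butyldimethylsilyloxy)-4-oxo-2-(2-phenylethyl)-4H-chromen-7-yl]oxy}-6-hydroxy-2-[2-(4-methoxyphenyl)ethyl]-5,6-dihydro-4H-chromen-4-one | COc1ccc(CCc2cc(=O)c3c(o2)C=C[C@@H](O)[C@@H]3Oc4cc5oc(CCc6ccccc6)cc(=O)c5cc4O[Si](C)(C)C(C)(C)C)cc1
F3 | step 10 | (5R,6S,7S,8S)-5-{[6-(tert-butyldimethylsilyloxy)-4-oxo-2-(2-phenylethyl)-4H-chromen-7-yl]oxy}-7,8-epoxy-6-hydroxy-2-[2-(4-methoxyphenyl)ethyl]-5,6,7,8-tetrahydro-4H-chromen-4-one | COc1ccc(CCc2cc(=O)c3c(o2)[C@H]4O[C@H]4[C@@H](O)[C@@H]3Oc5cc6oc(CCc7ccccc7)cc(=O)c6cc5O[Si](C)(C)C(C)(C)C)cc1
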